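## The problem

The target is a benzophenone with no stereocentre: ring B is a 3-hydroxyphenyl group and ring A is a fully substituted phloroglucinol nucleus. Numbering ring A from the carbon that carries the ketone (C1), C2 and C6 bear free, carbonyl-chelated hydroxyls, C3 and C5 bear 3-methylbut-2-enyl (prenyl) groups, and C4 bears the only methyl ether. The whole difficulty is regiochemical and sits on ring A: six contiguous substituents, two C-prenyl groups, and one of three ring oxygens methylated, the one flanked by both prenyl groups. Electrophilic prenylation of a phloroglucinol is the classical weak point of this family (O- against C-attack, mono-, di- and geminal dialkylation with loss of aromaticity). Prenyl groups ortho to free hydroxyls close to chromans under protic or Lewis acid and do not survive hydrogenation, which excludes a late Friedel–Crafts acylation and acid-labile or benzyl protecting groups. A late methylation would also have to tell the 4-OH from the 3'-OH of ring B. The feature that opens another way is that ring A has a local mirror plane through C1 and C4 and the 1,3,5-oxygen pattern of a folded polyketide. C2–C3–C4–C5–C6 with their substituents are the five carbons of a 3-oxopentanedioate (C2 and C6 the carboxyl carbons, C3 and C5 the α-carbons, C4 the ketone carbon as its methyl enol ether), and C1 with the exocyclic carbonyl and ring B is an acetophenone whose methyl carbon has been acylated twice.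

## Retrosynthesis

**10 ⇒ 9.** The first cut is the ring bond C1–C6, between the aroyl-bearing carbon and one of the two hydroxyl-bearing carbons. Forward, it is an intramolecular Claisen condensation of the open-chain keto ester 9, a tetraketide whose central carbonyl is masked as a methyl enol ether, followed by enolisation to the arene. Against the neighbouring cuts (aryl–carbonyl bond, ring–prenyl bonds, O–methyl bond) this one removes the arene itself, so no substituent has to be placed on an aromatic ring. 9 differs from 10 only by one methanol. The forward reaction must close through carbon and not oxygen, and by Claisen and not aldol condensation.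

**9 ⇒ 7 + 8.** The second cut is the bond C1–C2, again at C1. Both bonds from C1 then come from acylation of the methyl carbon of 1-(3-hydroxyphenyl)ethan-1-one 6, used as its dilithium phenoxide-enolate 7, which makes the ring construction a [5+1] annulation. The partner is the acyl imidazolide 8 of the half-ester 5. The cut next door (C2–C3) would need an aroylacetyl electrophile with an acidic methylene and a γ-carbanion, and gains nothing. The C25 chain 9 falls into a C8 ketone and one five-carbon chain. The forward reaction must acylate a ketone enolate at carbon with a donor that has an acidic C–H of its own, hence an activated leaving group and no isolation of 9.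

**5 ⇒ 4.** One O–methyl ester bond is cut: the half-ester 5 comes from the diester 4 by a single saponification. There is no regiochemical question, because the two ester groups of 4 are exchanged by a double-bond shift through the common dienolate. The forward reaction only has to stop after one hydrolysis.

**4 ⇒ 3.** The enol ether O–CH3 bond is cut. This is where the position of the methyl ether of 10 is decided: on the single ketone of the acyclic diester 3, not among several phenolic hydroxyls. The forward reaction must methylate the enolate at oxygen.

**3 ⇒ 1 + 2.** The two C–C bonds to the prenyl groups are cut at the sp3 α-carbons of dimethyl 3-oxopentanedioate 1, with 1-bromo-3-methylbut-2-ene 2 as electrophile. Enolate alkylation of a β-keto ester replaces the arene prenylation, and both prenyl groups are placed before any ring exists. The forward reaction must alkylate once at each α-carbon.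

## Roads not taken

**Alternative 1:** The most obvious plan keeps a bought phloroglucinol ring and cuts, in turn, the aryl–carbonyl bond, the two ring–prenyl bonds and the O–methyl bond. Forward: Friedel–Crafts or Hoesch acylation of phloroglucinol with a 3-hydroxybenzoic acid derivative gives (3-hydroxyphenyl)(2,4,6-trihydroxyphenyl)methanone A1. Double C-prenylation with prenyl bromide and base gives the diprenyl tetrol A2, and methylation of its 4-OH gives 10. The key step, the prenylation of A1, has to choose among four hydroxyls and two ring carbons, and it competes with geminal dialkylation and chroman formation. The methylation must then find the 4-OH, between two prenyl groups, in the presence of the 3'-OH. The chosen plan sets every one of these positions on acyclic carbons before the ring exists.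

**Alternative 2:** The two ring–prenyl bonds are cut by [3,3] logic. [3-(tert-Butyldimethylsilyloxy)phenyl](2,6-dihydroxy-4-methoxyphenyl)methanone A3 would be O-alkylated twice with a 2-methylbut-3-en-2-yl carbonate and Pd(PPh3)4 (zerovalent palladium) to the bis(1,1-dimethylallyl) ether A4. A double aromatic Claisen rearrangement to C3 and C5 and desilylation would then give 10. The rearrangement is regiochemically sound, but it needs two tertiary ethers at the two chelated hydroxyls that flank the ketone, the least nucleophilic and most hindered oxygens of the molecule. A3 itself already costs an acylation, a selective methylation and a protection. The sequence is at least twice as long as the chosen one.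

**Alternative 3:** Ring A is cut across C2–C3 and C5–C6 into two three-carbon pieces. Forward: [3+3] condensation of 2,10-dimethylundeca-2,9-dien-6-one A5 (as its bis-silyl enol ether) with malonyl dichloride gives 2,4-bis(3-methylbut-2-en-1-yl)benzene-1,3,5-triol A6, followed by C-aroylation and O-methylation. The ring construction here places only the prenyl groups. The aroylation of A6 needs the Lewis acid that closes chromans, and the hydroxyl to be methylated is the most hindered of three. The [5+1] plan brings in all six substituents with the ring.

Key step: step 4

Remark on the chemistry: the sp3 centres of 3, 4, 5, 8 and 9 and the enol ether geometry of 4, 5, 8 and 9 are expected as mixtures that are all erased in step 4. The SMILES therefore show no configuration at the sp3 centres, and show the E enol ether, the isomer that closes.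

## Route

Step 1
Reactants: 1 dimethyl 3-oxopentanedioate; 2 1-bromo-3-methylbut-2-ene (2 equiv)
Product: 3 dimethyl 2,4-bis(3-methylbut-2-en-1-yl)-3-oxopentanedioate
Conditions: NaH (1.05 equiv), THF, 0 °C, then 2 (1.0 equiv), rt; repeated once in the same flask
Reagents that add atoms: 1-bromo-3-methylbut-2-ene (2), CC(C)=CCBr
Why: Enolate alkylation of a β-keto ester; after the first alkylation the unsubstituted methylene is the more acidic and less hindered site, so the second prenyl group should enter at the other α-carbon, and the diastereomer mixture is of no consequence.

Step 2
Reactants: 3 dimethyl 2,4-bis(3-methylbut-2-en-1-yl)-3-oxopentanedioate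
Product: 4 dimethyl (2E)-3-methoxy-2,4-bis(3-methylbut-2-en-1-yl)pent-2-enedioate
Conditions: Cs2CO3 (1.5 equiv), Me2SO4 (1.2 equiv), DMF, 0 °C → rt
Reagents that add atoms: dimethyl sulfate, COS(=O)(=O)OC
Why: O-alkylation of a β-keto ester enolate; a cesium enolate in a dipolar aprotic solvent with a hard methylating agent should react at oxygen, and C-methylation would have to build a quaternary carbon between a prenyl group and a branched ketone.

Step 3
Reactants: 4 dimethyl (2E)-3-methoxy-2,4-bis(3-methylbut-2-en-1-yl)pent-2-enedioate
Product: 5 (3E)-3,5-dimethoxy-5-oxo-2,4-bis(3-methylbut-2-en-1-yl)pent-3-enoic acid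
Conditions: LiOH·H2O (1.1 equiv), THF–H2O 3:1, 0 °C → rt; 1 M HCl to pH 4, 0 °C
Reagents that add atoms: lithium hydroxide monohydrate (hydroxide oxygen of the carboxyl group), [Li+].[OH-].O
Why: Ester saponification that should stop at the half-ester, because the monocarboxylate and its dienolate repel hydroxide; which ester reacts does not matter, since both half-esters are double-bond tautomers that give one dienolate in step 4.

Step 4
Reactants: 5 (3E)-3,5-dimethoxy-5-oxo-2,4-bis(3-methylbut-2-en-1-yl)pent-3-enoic acid; 6 1-(3-hydroxyphenyl)ethan-1-one (3 equiv, excess recoverable)
Product: 10 (3-hydroxyphenyl)[2,6-dihydroxy-4-methoxy-3,5-bis(3-methylbut-2-en-1-yl)phenyl]methanone, via dilithium phenoxide-enolate 7 (not isolated), via acyl imidazolide 8 (not isolated), via triketo ester 9 (not isolated)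
Conditions: 5, 1,1'-carbonyldiimidazole (1.05 equiv), THF, 0 °C → rt (gives 8); 6 (3.0 equiv), LiN(SiMe3)2 (6.1 equiv), THF, −78 → −20 °C (gives 7); 8 added to 7 at −78 °C, then 0 °C; Mg(OMe)2 (4 equiv), MeOH, 60 °C; 1 M HCl, 0 °C
Reagents that add atoms: 1,1'-carbonyldiimidazole, O=C(n1ccnc1)n1ccnc1 (imidazolyl group of intermediate 8 only); LiN(SiMe3)2, [Li+].C[Si](C)(C)[N-][Si](C)(C)C (lithium of intermediate 7 only); no reagent atom remains in 10
Why: 1,1'-Carbonyldiimidazole turns acid 5 into the acyl imidazolide 8, and the dilithium phenoxide-enolate 7 is acylated at carbon, its most basic site, as polyanions of hydroxyacetophenones are by acyl donors (Claisen-type ketone acylation); proton transfer from the doubly activated C–H of 8 should not take the donor out of play, because elimination–addition through the dienolate (E1cB, imidazolide as leaving group) delivers the acyl group to the same enolate carbon. The product is the lithium diketonate of 9, in which C1 now carries C2. Mg(OMe)2 then chelates the 1,3-diketonate, and its central carbon attacks the methyl ester in an intramolecular Claisen (Dieckmann) condensation, a 6-(enolexo)-exo-trig closure that forms the C1–C6 bond of ring A; loss of methoxide and enolisation give the arene as its magnesium chelate, which makes the closure irreversible. The closest known reaction type is the Claisen cyclisation of 3,5,7-trioxoalkanoates and of 6-(2-oxoalkyl)-4-methoxy-2-pyranones to acylphloroglucinols with KOH or Mg(OMe)2, the laboratory counterpart of benzophenone synthase. The selectivity needed is closure through carbon and by Claisen, not aldol, condensation: the aldol (resorcylate) mode is shut because the α-carbon of the ester is a fully substituted enol ether carbon that could only give a quaternary aldol unable to aromatise, and a lactone formed through oxygen is reopened by methoxide and fed back. The enol ether geometry is no constraint, since deprotonation at the prenylated sp3 carbon gives a dienolate in which the C2–C3 bond can rotate, so both isomers reach the cis arrangement that closes. No stereocentre is formed, and the regiochemistry of ring A is fixed by construction: the enol ether carbon becomes C4, the two alkylated carbons C3 and C5, the two carboxyl carbons C2 and C6.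

## Compound list

1 | dimethyl 3-oxopentanedioate (dimethyl 1,3-acetonedicarboxylate) | COC(=O)CC(=O)CC(=O)OC | starting material
2 | 1-bromo-3-methylbut-2-ene (prenyl bromide) | CC(C)=CCBr | starting material
3 | dimethyl 2,4-bis(3-methylbut-2-en-1-yl)-3-oxopentanedioate (diastereomer mixture) | COC(=O)C(CC=C(C)C)C(=O)C(CC=C(C)C)C(=O)OC | intermediate
4 | dimethyl (2E)-3-methoxy-2,4-bis(3-methylbut-2-en-1-yl)pent-2-enedioate (racemic, E/Z mixture expected) | COC(=O)/C(CC=C(C)C)=C(OC)\C(CC=C(C)C)C(=O)OC | intermediate
5 | (3E)-3,5-dimethoxy-5-oxo-2,4-bis(3-methylbut-2-en-1-yl)pent-3-enoic acid (racemic; double-bond tautomer and Z isomer equivalent in use) | OC(=O)C(CC=C(C)C)/C(OC)=C(CC=C(C)C)\C(=O)OC | intermediate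
6 | 1-(3-hydroxyphenyl)ethan-1-one | CC(=O)c1cccc(O)c1 | starting material
7 | dilithium 3-(1-oxidoethenyl)phenolate | [Li+].[Li+].C=C([O-])c1cccc([O-])c1 | intermediate (not isolated)
8 | methyl (2E)-5-(1H-imidazol-1-yl)-3-methoxy-2,4-bis(3-methylbut-2-en-1-yl)-5-oxopent-2-enoate | COC(=O)/C(CC=C(C)C)=C(OC)\C(CC=C(C)C)C(=O)n1ccnc1 | intermediate (not isolated)
9 | methyl (2E)-7-(3-hydroxyphenyl)-3-methoxy-2,4-bis(3-methylbut-2-en-1-yl)-5,7-dioxohept-2-enoate | COC(=O)/C(CC=C(C)C)=C(OC)\C(CC=C(C)C)C(=O)CC(=O)c1cccc(O)c1 | intermediate (not isolated)
10 | (3-hydroxyphenyl)[2,6-dihydroxy-4-methoxy-3,5-bis(3-methylbut-2-en-1-yl)phenyl]methanone | COc1c(CC=C(C)C)c(O)c(C(=O)c2cccc(O)c2)c(O)c1CC=C(C)C | target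

## Step count and least certain steps

Total step count: 4. Longest linear sequence: 4 steps (1 → 3 → 4 → 5 → 10); 2 and 6 are bought.

**Step 4 (key step).** The most likely failure is that proton transfer from the acyl donor to the enolate outruns C-acylation, so that the donor is consumed by self-condensation. Further risks are closure of the chain through oxygen (lactonisation, or conjugate displacement of the enol ether methoxide to a 4-pyranone) and retro-Claisen cleavage of the diketone by methoxide before the ring closes. The fallback sets out from 5 and comes back at 9. Cyclodehydration of 5 with N,N'-dicyclohexylcarbodiimide in CH2Cl2 at 0 °C should give 4,6-dimethoxy-3,5-bis(3-methylbut-2-en-1-yl)-2H-pyran-2-one F1, an internal enol ester of the half-ester that has no acidic C–H. Added to 7, F1 should be attacked at its lactone carbonyl and open to the dienolate of 9, which is closed with Mg(OMe)2 as before. The plan thereby becomes a pyranone-to-benzene ring transformation in which proton transfer cannot compete.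

**Step 2.** Methylation at carbon in place of oxygen would give a quaternary keto diester that is useless for the route. The fallback changes the order of events, sets out from 1 and comes back at 4. Trimethyl orthoformate with catalytic H2SO4 in methanol converts 1, which has no acid-sensitive alkene, into dimethyl (2E)-3-methoxypent-2-enedioate F2. Two successive alkylations of F2 with NaH and 2 in THF then place the prenyl groups at C2 and C4 through the glutaconate anion. The price is a less certain site of the second alkylation.

**Step 3.** The hydrolysis may run on to the diacid or stall once the substrate is ionised to its dienolate, and hydroxide may displace the enol ether methoxide by conjugate addition. The fallback sets out from 4 and comes back at 5. Exhaustive ester cleavage with KOSiMe3 (2.5 equiv) in THF gives (2E)-3-methoxy-2,4-bis(3-methylbut-2-en-1-yl)pent-2-enedioic acid F3. N,N'-Dicyclohexylcarbodiimide closes F3 to 4-methoxy-3,5-bis(3-methylbut-2-en-1-yl)-2H-pyran-2,6(3H)-dione F4, and methanol opens this anhydride to exactly one half-ester, 5.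

**Step 1.** Double alkylation at one α-carbon, O-alkylation or a third alkylation would lower the share of the 2,4-dialkyl product. The fallback sets out from 2 and comes back at 3, and places each prenyl group on its own carbon before the chain is joined. Commercial dimethyl malonate is alkylated with 2 (NaH, THF) to dimethyl 2-(3-methylbut-2-en-1-yl)propanedioate F5. One equivalent of KOH in methanol gives 2-(methoxycarbonyl)-5-methylhex-4-enoic acid F6. Half of F6 is converted with 1,1'-carbonyldiimidazole into methyl 2-(1H-imidazole-1-carbonyl)-5-methylhex-4-enoate F7. F7 then acylates the magnesium enolate of the other half (MgCl2, Et3N, THF), and decarboxylation gives 3.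

## Further compounds

F1 | step 4 | 4,6-dimethoxy-3,5-bis(3-methylbut-2-en-1-yl)-2H-pyran-2-one | COc1oc(=O)c(CC=C(C)C)c(OC)c1CC=C(C)C
F2 | step 2 | dimethyl (2E)-3-methoxypent-2-enedioate | COC(=O)/C=C(OC)\CC(=O)OC
F3 | step 3 | (2E)-3-methoxy-2,4-bis(3-methylbut-2-en-1-yl)pent-2-enedioic acid | OC(=O)/C(CC=C(C)C)=C(OC)\C(CC=C(C)C)C(=O)O
F4 | step 3 | 4-methoxy-3,5-bis(3-methylbut-2-en-1-yl)-2H-pyran-2,6(3H)-dione | COC1=C(CC=C(C)C)C(=O)OC(=O)C1CC=C(C)C
F5 | step 1 | dimethyl 2-(3-methylbut-2-en-1-yl)propanedioate | COC(=O)C(CC=C(C)C)C(=O)OC
F6 | step 1 | 2-(methoxycarbonyl)-5-methylhex-4-enoic acid | OC(=O)C(CC=C(C)C)C(=O)OC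
F7 | step 1 | methyl 2-(1H-imidazole-1-carbonyl)-5-methylhex-4-enoate | COC(=O)C(CC=C(C)C)C(=O)n1ccnc1
A1 | alternative 1 | (3-hydroxyphenyl)(2,4,6-trihydroxyphenyl)methanone | O=C(c1cccc(O)c1)c1c(O)cc(O)cc1O
A2 | alternative 1 | (3-hydroxyphenyl)[2,4,6-trihydroxy-3,5-bis(3-methylbut-2-en-1-yl)phenyl]methanone | CC(C)=CCc1c(O)c(CC=C(C)C)c(O)c(C(=O)c2cccc(O)c2)c1O
A3 | alternative 2 | [3-(tert-butyldimethylsilyloxy)phenyl](2,6-dihydroxy-4-methoxyphenyl)methanone | COc1cc(O)c(C(=O)c2cccc(O[Si](C)(C)C(C)(C)C)c2)c(O)c1
A4 | alternative 2 | [3-(tert-butyldimethylsilyloxy)phenyl]{4-methoxy-2,6-bis[(2-methylbut-3-en-2-yl)oxy]phenyl}methanone | COc1cc(OC(C)(C)C=C)c(C(=O)c2cccc(O[Si](C)(C)C(C)(C)C)c2)c(OC(C)(C)C=C)c1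
A5 | alternative 3 | 2,10-dimethylundeca-2,9-dien-6-one | CC(C)=CCCC(=O)CCC=C(C)C
A6 | alternative 3 | 2,4-bis(3-methylbut-2-en-1-yl)benzene-1,3,5-triol | CC(C)=CCc1c(O)cc(O)c(CC=C(C)C)c1O
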